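**Strategy**

The decalin is unravelled to a linear dienyne. An In(III)-triggered, alkyne-initiated cation–olefin bicyclization forms C4–C5 and then C9–C10, so that ring B (C5–C6–C7–C8–C9–C10) closes last. The step exploits three features: the C4=C15H2 exocyclic methylene next to C3–O in ring A (a terminal alkyne attacked at C4), the trans C5–H/C10–CH3 ring fusion (anti addition across an (E)-C5=C10 alkene) and the C8 oxygen (a C8=C9 silyl enol ether terminator). One operation builds both rings and the C5 and C10 stereocentres. The precursor carries the C1, C3 and C7 stereocentres, set by asymmetric aldol, transfer hydrogenation and Evans alkylation.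

Key step: step 11

Remark (numbering): bicyclic compounds carry eudesmane numbering (C1–C10 decalin, C14 = methyl on C10, C15 = methylene carbon on C4, isopropyl on C7); the same atom labels are used for the acyclic precursors. TBS = tert-butyldimethylsilyl, TES = triethylsilyl.

Remark (assumption): the sense of induction of the zinc–ProPhenol aldol in step 1 is not predicted with certainty for this enal; the ligand antipode is the one that delivers the (R)-carbinol, and the other antipode is used if the first run shows the opposite sense.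

**Route**

Step 1
Reactants: 1 (2E)-4-acetoxy-2-methylbut-2-enal; 2 4-(trimethylsilyl)but-3-yn-2-one
Product: 3 (2E,4R)-4-hydroxy-3-methyl-6-oxo-8-(trimethylsilyl)oct-2-en-7-yn-1-yl acetate
Conditions: (S,S)-ProPhenol (10 mol%), Et2Zn (20 mol%), 4 Å MS, THF, −20 °C
Reagents that add atoms: none
Why: Direct catalytic asymmetric aldol addition, in which the dinuclear zinc–ProPhenol catalyst forms the zinc enolate of the methyl ynone and delivers it to one face of the non-enolisable α-methyl enal, which should set C4 (C1 of the target) as R.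

Step 2
Reactants: 3 (2E,4R)-4-hydroxy-3-methyl-6-oxo-8-(trimethylsilyl)oct-2-en-7-yn-1-yl acetate
Product: 4 (2E,4R)-4-(TBSO)-3-methyl-6-oxo-8-(trimethylsilyl)oct-2-en-7-yn-1-yl acetate
Conditions: TBSOTf, 2,6-lutidine, CH2Cl2, −78 °C
Reagents that add atoms: tert-butyldimethylsilyl triflate, CC(C)(C)[Si](C)(C)OS(=O)(=O)C(F)(F)F
Why: Silyl triflate silylation of the secondary allylic alcohol with a hindered base at low temperature should avoid retro-aldol or β-elimination of the β-hydroxy ynone and touches no stereocentre.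

Step 3
Reactants: 4 (2E,4R)-4-(TBSO)-3-methyl-6-oxo-8-(trimethylsilyl)oct-2-en-7-yn-1-yl acetate
Product: 5 (2E,4R,6S)-4-(TBSO)-6-hydroxy-3-methyl-8-(trimethylsilyl)oct-2-en-7-yn-1-yl acetate
Conditions: Ru[(S,S)-TsDPEN](p-cymene) (2 mol%), i-PrOH, rt
Reagents that add atoms: none
Why: Noyori asymmetric transfer hydrogenation of the conjugated ynone is reagent-controlled (the alkynyl group takes the place of the aryl group of the acetophenone model), so the (S,S)-catalyst should give the (6S)-propargylic alcohol, 1,3-syn to C4–O, while ester, alkene and silyl groups stay untouched.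

Step 4
Reactants: 5 (2E,4R,6S)-4-(TBSO)-6-hydroxy-3-methyl-8-(trimethylsilyl)oct-2-en-7-yn-1-yl acetate
Product: 6 (2E,4R,6S)-4-(TBSO)-3-methyl-6-(TESO)-8-(trimethylsilyl)oct-2-en-7-yn-1-yl acetate
Conditions: TESCl, imidazole, DMF, 0 °C
Reagents that add atoms: chlorotriethylsilane, CC[Si](Cl)(CC)CC
Why: Standard silylation of the unhindered propargylic alcohol gives a silyl ether on the future C3 oxygen that is more acid-labile than the TBS ethers and can later be removed alone.

Step 5
Reactants: 6 (2E,4R,6S)-4-(TBSO)-3-methyl-6-(TESO)-8-(trimethylsilyl)oct-2-en-7-yn-1-yl acetate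
Product: 7 (2E,4R,6S)-4-(TBSO)-3-methyl-6-(TESO)oct-2-en-7-yn-1-ol
Conditions: K2CO3 (0.3 equiv), MeOH, 0 °C to rt
Reagents that add atoms: none
Why: Mild methanolysis cleaves the alkynyl C–Si bond and the acetate in one operation, whereas secondary TES and TBS ethers are stable to these conditions.

Step 6
Reactants: 7 (2E,4R,6S)-4-(TBSO)-3-methyl-6-(TESO)oct-2-en-7-yn-1-ol
Product: 8 (2E,4R,6S)-1-bromo-4-(TBSO)-3-methyl-6-(TESO)oct-2-en-7-yne
Conditions: CBr4, PPh3, CH2Cl2, −20 to 0 °C
Reagents that add atoms: carbon tetrabromide, BrC(Br)(Br)Br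
Why: Appel bromination of the primary allylic alcohol proceeds by SN2 displacement of the alkoxyphosphonium ion, without allylic transposition or loss of the E geometry, under near-neutral conditions that both silyl ethers and the alkyne tolerate.

Step 7
Reactants: 8 (2E,4R,6S)-1-bromo-4-(TBSO)-3-methyl-6-(TESO)oct-2-en-7-yne; 9 (4R)-4-benzyl-3-(3-methylbutanoyl)-1,3-oxazolidin-2-one
Product: 11 (4R)-4-benzyl-3-[(2R,4E,6R,8S)-6-(TBSO)-5-methyl-2-(propan-2-yl)-8-(TESO)dec-4-en-9-ynoyl]-1,3-oxazolidin-2-one, via sodium Z-enolate 10 (not isolated)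
Conditions: 9 (1.5 equiv), NaHMDS, THF, −78 °C; then 8, −78 to −30 °C
Reagents that add atoms: none
Why: Evans asymmetric alkylation, in which the chelated sodium (Z)-enolate is attacked by the reactive primary allylic bromide on the face opposite the benzyl group, setting C2 of the acyl chain (C7 of the target) as R, while the imide enolate is not basic enough to deprotonate the terminal alkyne.

Step 8
Reactants: 11 (4R)-4-benzyl-3-[(2R,4E,6R,8S)-6-(TBSO)-5-methyl-2-(propan-2-yl)-8-(TESO)dec-4-en-9-ynoyl]-1,3-oxazolidin-2-one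
Product: 13 (2R,4E,6R,8S)-6-(TBSO)-5-methyl-2-(propan-2-yl)-8-(TESO)dec-4-en-9-ynoic acid, via peroxy acid 12 (not isolated)
Conditions: LiOH, H2O2, THF/H2O, 0 °C; Na2SO3; 1 M HCl to pH 4
Reagents that add atoms: hydrogen peroxide (as LiOOH), OO
Why: Lithium hydroperoxide attacks the exocyclic imide carbonyl selectively (Evans auxiliary cleavage), sulfite reduces the peracid, and the α-stereocentre should not epimerise under these conditions.

Step 9
Reactants: 13 (2R,4E,6R,8S)-6-(TBSO)-5-methyl-2-(propan-2-yl)-8-(TESO)dec-4-en-9-ynoic acid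
Product: 15 (3R,5E,7R,9S)-7-(TBSO)-6-methyl-3-(propan-2-yl)-9-(TESO)undec-5-en-10-yn-2-one, via trilithium gem-diolate 14 (not isolated)
Conditions: MeLi (4 equiv), Et2O, −78 to 0 °C; inverse quench into cold aq. NH4Cl
Reagents that add atoms: methyllithium, [Li]C
Why: Addition of methyllithium to the lithium carboxylate stops at the stable gem-diolate, which collapses to the methyl ketone only on the inverse aqueous quench, so over-addition is avoided, the acetylide formed in the flask is reprotonated on work-up and the isopropyl-flanked C3 stereocentre should not be enolised.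

Step 10
Reactants: 15 (3R,5E,7R,9S)-7-(TBSO)-6-methyl-3-(propan-2-yl)-9-(TESO)undec-5-en-10-yn-2-one
Product: 16 (3R,5E,7R,9S)-2,7-bis(TBSO)-6-methyl-3-(propan-2-yl)-9-(TESO)undeca-1,5-dien-10-yne
Conditions: TBSOTf (1.2 equiv), Et3N, CH2Cl2, −78 °C
Reagents that add atoms: tert-butyldimethylsilyl triflate, CC(C)(C)[Si](C)(C)OS(=O)(=O)C(F)(F)F
Why: Soft enolisation (silyl triflate/amine) removes a proton from the unhindered methyl group rather than from the isopropyl-flanked tertiary C–H, which should give the terminal 2-silyloxyalkene regioselectively and leave the adjacent stereocentre and the terminal alkyne untouched.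

Step 11
Reactants: 16 (3R,5E,7R,9S)-2,7-bis(TBSO)-6-methyl-3-(propan-2-yl)-9-(TESO)undeca-1,5-dien-10-yne
Product: 18 (1R,3S,5S,7R,10R)-1-(TBSO)-3-(TESO)eudesm-4(15)-en-8-one, via vinylindium dibromide 17 (not isolated)
Conditions: InBr3 (1.2 equiv), 2,6-di-tert-butylpyridine (0.2 equiv), 4 Å MS, CH2Cl2 (0.01 M), −40 to −10 °C; then sat. aq. NH4Cl
Reagents that add atoms: none
Why: In(III) π-activates the terminal alkyne, C5 of the (E)-C5=C10 alkene attacks the internal alkyne carbon C4 anti to indium (ring A, 6-exo-dig at the alkyne and endo at the alkene), and the tertiary C10 cation is captured by C9 of the silyl enol ether (ring B, 6-endo at the enol ether), the silyloxocarbenium ion losing its silyl group to bromide to give the C8 ketone while the C15–In bond of 17 is protonated on work-up to the exocyclic methylene. The closest known reaction type is the In(III)-catalysed alkyne-initiated cation–olefin polycyclization of polyenynes that bear a propargylic silyl ether, combined with the silyl enol ether termination known from Lewis acid epoxy-polyene cyclizations. C5 and C10 are set by anti addition across the E alkene through a chair–chair array (trans fusion, H-5 α, CH3-10 β), and the absolute sense is fixed by the stereocentres already present: the syn-1,3-bis(silyloxy) unit at C1/C3 can only sit diequatorial (the other chair would place both silyloxy groups 1,3-diaxial) and the C7 isopropyl group is equatorial in the same array. The step needs the C10 cation to be trapped by C9 faster than it loses a proton or accepts a 1,2-hydride from C1, which the nucleophilicity and proximity of the enol ether and the position of the C1–H bond well off the axis of the C10 p-orbital in the chair should secure, while attack at C4 and not at C15 follows from ring size and cation stability. Indium is used in a stoichiometric amount because the silyl enol ether terminus releases a silyl cation equivalent and not the proton that would turn a catalyst over.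

Step 12
Reactants: 18 (1R,3S,5S,7R,10R)-1-(TBSO)-3-(TESO)eudesm-4(15)-en-8-one
Product: 19 (1R,3S,5S,7R,8S,10R)-1-(TBSO)-3-(TESO)eudesm-4(15)-en-8-ol (8α-OH)
Conditions: Li (10 equiv), NH3(l)/THF, t-BuOH (2 equiv), −78 °C; solid NH4Cl
Reagents that add atoms: none
Why: Dissolving-metal reduction of the hindered cyclohexanone is thermodynamically controlled and should give the equatorial 8α-alcohol (trans to the equatorial C7 isopropyl group), whereas hydride reagents would be diverted to the axial alcohol by the 1,3-diaxial C10 methyl group, and the isolated alkene and the silyl ethers are inert.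

Step 13
Reactants: 19 (1R,3S,5S,7R,8S,10R)-1-(TBSO)-3-(TESO)eudesm-4(15)-en-8-ol
Product: 20 (1R,3S,5S,7R,8S,10R)-1,8-bis(TBSO)-3-(TESO)eudesm-4(15)-ene
Conditions: TBSOTf, 2,6-lutidine, CH2Cl2, 0 °C
Reagents that add atoms: tert-butyldimethylsilyl triflate, CC(C)(C)[Si](C)(C)OS(=O)(=O)C(F)(F)F
Why: Silyl triflate with 2,6-lutidine silylates the hindered secondary C8 alcohol without affecting the TES ether or the exocyclic alkene.

Step 14
Reactants: 20 (1R,3S,5S,7R,8S,10R)-1,8-bis(TBSO)-3-(TESO)eudesm-4(15)-ene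
Product: 21 (1R,3S,5S,7R,8S,10R)-1,8-bis(TBSO)eudesm-4(15)-en-3-ol (3β-OH)
Conditions: PPTS (0.2 equiv), MeOH/CH2Cl2, 0 °C
Reagents that add atoms: none
Why: Acid-catalysed methanolysis discriminates by silyl group, the TES ether being cleaved far faster than the two secondary TBS ethers (neopentylic at C1, flanked by isopropyl at C8), so only the allylic C3 alcohol should be released, with retention.

Step 15
Reactants: 22 caffeic acid
Product: 24 (2E)-3-[3,4-bis(TBSO)phenyl]prop-2-enoic acid, via silyl ester 23 (not isolated)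
Conditions: TBSCl (3.5 equiv), imidazole, DMF, rt; then AcOH/THF/H2O, rt
Reagents that add atoms: tert-butyldimethylsilyl chloride, CC(C)(C)[Si](C)(C)Cl
Why: Exhaustive silylation followed by selective hydrolysis of the labile silyl ester leaves the two aryl TBS ethers, giving an acid whose protecting groups match those of the alcohol partner.

Step 16
Reactants: 21 (1R,3S,5S,7R,8S,10R)-1,8-bis(TBSO)eudesm-4(15)-en-3-ol; 24 (2E)-3-[3,4-bis(TBSO)phenyl]prop-2-enoic acid
Product: 25 (1R,3S,5S,7R,8S,10R)-1,8-bis(TBSO)eudesm-4(15)-en-3-yl (2E)-3-[3,4-bis(TBSO)phenyl]prop-2-enoate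
Conditions: EDC·HCl, DMAP, CH2Cl2, rt
Reagents that add atoms: none
Why: Steglich esterification acylates the only free hydroxyl group, the unhindered allylic C3–OH, with retention of configuration and without isomerising the (E)-cinnamate.

Step 17
Reactants: 25 (1R,3S,5S,7R,8S,10R)-1,8-bis(TBSO)eudesm-4(15)-en-3-yl (2E)-3-[3,4-bis(TBSO)phenyl]prop-2-enoate
Product: 26 (1R,3S,5S,7R,8S,10R)-1,8-dihydroxyeudesm-4(15)-en-3-yl (2E)-3-(3,4-dihydroxyphenyl)prop-2-enoate (CNP0264533.1)
Conditions: HF·pyridine, pyridine, THF, 0 °C to rt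
Reagents that add atoms: none
Why: Buffered HF·pyridine should remove the two alkyl and two aryl TBS ethers in one operation (global desilylation) while the allylic cinnamate ester, the exocyclic alkene and the catechol survive the mildly acidic, non-nucleophilic conditions.

**Compound list**

1 | (2E)-4-acetoxy-2-methylbut-2-enal | CC(=O)OC/C=C(\C)C=O | starting material
2 | 4-(trimethylsilyl)but-3-yn-2-one | CC(=O)C#C[Si](C)(C)C | starting material
3 | (2E,4R)-4-hydroxy-3-methyl-6-oxo-8-(trimethylsilyl)oct-2-en-7-yn-1-yl acetate | C[Si](C)(C)C#CC(=O)C[C@@H](O)/C(C)=C/COC(C)=O | intermediate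
4 | (2E,4R)-4-(TBSO)-3-methyl-6-oxo-8-(trimethylsilyl)oct-2-en-7-yn-1-yl acetate | C[Si](C)(C)C#CC(=O)C[C@@H](O[Si](C)(C)C(C)(C)C)/C(C)=C/COC(C)=O | intermediate
5 | (2E,4R,6S)-4-(TBSO)-6-hydroxy-3-methyl-8-(trimethylsilyl)oct-2-en-7-yn-1-yl acetate | C[Si](C)(C)C#C[C@@H](O)C[C@@H](O[Si](C)(C)C(C)(C)C)/C(C)=C/COC(C)=O | intermediate
6 | (2E,4R,6S)-4-(TBSO)-3-methyl-6-(TESO)-8-(trimethylsilyl)oct-2-en-7-yn-1-yl acetate | C[Si](C)(C)C#C[C@@H](O[Si](CC)(CC)CC)C[C@@H](O[Si](C)(C)C(C)(C)C)/C(C)=C/COC(C)=O | intermediate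
7 | (2E,4R,6S)-4-(TBSO)-3-methyl-6-(TESO)oct-2-en-7-yn-1-ol | C#C[C@@H](O[Si](CC)(CC)CC)C[C@@H](O[Si](C)(C)C(C)(C)C)/C(C)=C/CO | intermediate
8 | (2E,4R,6S)-1-bromo-4-(TBSO)-3-methyl-6-(TESO)oct-2-en-7-yne | C#C[C@@H](O[Si](CC)(CC)CC)C[C@@H](O[Si](C)(C)C(C)(C)C)/C(C)=C/CBr | intermediate
9 | (4R)-4-benzyl-3-(3-methylbutanoyl)-1,3-oxazolidin-2-one | CC(C)CC(=O)N1[C@H](Cc2ccccc2)COC1=O | starting material
10 | sodium (Z)-enolate of 9 | CC(C)/C=C(\[O-])N1[C@H](Cc2ccccc2)COC1=O.[Na+] | intermediate (not isolated)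
11 | (4R)-4-benzyl-3-[(2R,4E,6R,8S)-6-(TBSO)-5-methyl-2-(propan-2-yl)-8-(TESO)dec-4-en-9-ynoyl]-1,3-oxazolidin-2-one | C#C[C@@H](O[Si](CC)(CC)CC)C[C@@H](O[Si](C)(C)C(C)(C)C)/C(C)=C/C[C@H](C(C)C)C(=O)N1[C@H](Cc2ccccc2)COC1=O | intermediate
12 | (2R,4E,6R,8S)-6-(TBSO)-5-methyl-2-(propan-2-yl)-8-(TESO)dec-4-en-9-yneperoxoic acid | C#C[C@@H](O[Si](CC)(CC)CC)C[C@@H](O[Si](C)(C)C(C)(C)C)/C(C)=C/C[C@H](C(C)C)C(=O)OO | intermediate (not isolated)
13 | (2R,4E,6R,8S)-6-(TBSO)-5-methyl-2-(propan-2-yl)-8-(TESO)dec-4-en-9-ynoic acid | C#C[C@@H](O[Si](CC)(CC)CC)C[C@@H](O[Si](C)(C)C(C)(C)C)/C(C)=C/C[C@H](C(C)C)C(=O)O | intermediate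
14 | trilithium salt of the gem-diolate of 15 (lithium acetylide, dilithium 2,2-diolate) | [Li+].[Li+].[Li+].[C-]#C[C@@H](O[Si](CC)(CC)CC)C[C@@H](O[Si](C)(C)C(C)(C)C)/C(C)=C/C[C@H](C(C)C)C(C)([O-])[O-] | intermediate (not isolated)
15 | (3R,5E,7R,9S)-7-(TBSO)-6-methyl-3-(propan-2-yl)-9-(TESO)undec-5-en-10-yn-2-one | C#C[C@@H](O[Si](CC)(CC)CC)C[C@@H](O[Si](C)(C)C(C)(C)C)/C(C)=C/C[C@H](C(C)C)C(C)=O | intermediate
16 | (3R,5E,7R,9S)-2,7-bis(TBSO)-6-methyl-3-(propan-2-yl)-9-(TESO)undeca-1,5-dien-10-yne (TBS enol ether of 15) | C#C[C@@H](O[Si](CC)(CC)CC)C[C@@H](O[Si](C)(C)C(C)(C)C)/C(C)=C/C[C@H](C(C)C)C(=C)O[Si](C)(C)C(C)(C)C | intermediate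
17 | (Z)-15-(dibromoindio) derivative of 18 (vinylindium; In on C15 cis to C3) | Br[In](Br)/C=C1\[C@@H](O[Si](CC)(CC)CC)C[C@@H](O[Si](C)(C)C(C)(C)C)[C@]2(C)CC(=O)[C@@H](C(C)C)C[C@@H]12 | intermediate (not isolated)
18 | (1R,3S,5S,7R,10R)-1-(TBSO)-3-(TESO)eudesm-4(15)-en-8-one (1β-OTBS, 3β-OTES, 5α-H, 7β-isopropyl, 10β-CH3) | C=C1[C@@H](O[Si](CC)(CC)CC)C[C@@H](O[Si](C)(C)C(C)(C)C)[C@]2(C)CC(=O)[C@@H](C(C)C)C[C@@H]12 | intermediate
19 | (1R,3S,5S,7R,8S,10R)-1-(TBSO)-3-(TESO)eudesm-4(15)-en-8-ol (8α-OH) | C=C1[C@@H](O[Si](CC)(CC)CC)C[C@@H](O[Si](C)(C)C(C)(C)C)[C@]2(C)C[C@H](O)[C@@H](C(C)C)C[C@@H]12 | intermediate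
20 | (1R,3S,5S,7R,8S,10R)-1,8-bis(TBSO)-3-(TESO)eudesm-4(15)-ene | C=C1[C@@H](O[Si](CC)(CC)CC)C[C@@H](O[Si](C)(C)C(C)(C)C)[C@]2(C)C[C@H](O[Si](C)(C)C(C)(C)C)[C@@H](C(C)C)C[C@@H]12 | intermediate
21 | (1R,3S,5S,7R,8S,10R)-1,8-bis(TBSO)eudesm-4(15)-en-3-ol (3β-OH) | C=C1[C@@H](O)C[C@@H](O[Si](C)(C)C(C)(C)C)[C@]2(C)C[C@H](O[Si](C)(C)C(C)(C)C)[C@@H](C(C)C)C[C@@H]12 | intermediate
22 | caffeic acid, (2E)-3-(3,4-dihydroxyphenyl)prop-2-enoic acid | O=C(O)/C=C/c1ccc(O)c(O)c1 | starting material
23 | tert-butyldimethylsilyl (2E)-3-[3,4-bis(TBSO)phenyl]prop-2-enoate | CC(C)(C)[Si](C)(C)OC(=O)/C=C/c1ccc(O[Si](C)(C)C(C)(C)C)c(O[Si](C)(C)C(C)(C)C)c1 | intermediate (not isolated)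
24 | (2E)-3-[3,4-bis(TBSO)phenyl]prop-2-enoic acid | O=C(O)/C=C/c1ccc(O[Si](C)(C)C(C)(C)C)c(O[Si](C)(C)C(C)(C)C)c1 | intermediate
25 | (1R,3S,5S,7R,8S,10R)-1,8-bis(TBSO)eudesm-4(15)-en-3-yl (2E)-3-[3,4-bis(TBSO)phenyl]prop-2-enoate | C=C1[C@@H](OC(=O)/C=C/c3ccc(O[Si](C)(C)C(C)(C)C)c(O[Si](C)(C)C(C)(C)C)c3)C[C@@H](O[Si](C)(C)C(C)(C)C)[C@]2(C)C[C@H](O[Si](C)(C)C(C)(C)C)[C@@H](C(C)C)C[C@@H]12 | intermediate
26 | (1R,3S,5S,7R,8S,10R)-1,8-dihydroxyeudesm-4(15)-en-3-yl (2E)-3-(3,4-dihydroxyphenyl)prop-2-enoate (1β,8α-dihydroxy, 3β-O-caffeoyl; CNP0264533.1) | C=C1[C@@H](OC(=O)/C=C/c2ccc(O)c(O)c2)C[C@@H](O)[C@]2(C)C[C@H](O)[C@@H](C(C)C)C[C@@H]12 | target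

**Step count and risks**

Total step count: 17. Longest linear sequence: 16 (steps 1–14, 16 and 17; step 15 is a one-step side branch).

Steps most likely to fail:

1. Step 11. The enol silane may be desilylated before it can act, the C10 cation may be intercepted (proton loss, or 1,2-hydride shift from C1) before ring B closes, or the allylic C1 silyl ether may ionise. Allylic strain between the equatorial C3 silyloxy group and the C15–In unit may also slow the first closure. The fallback sets out from acid 13 and replaces the silyl terminator by a β-keto ester whose enol ends the cascade with release of a proton, so that indium turns over and no silyl transfer is needed. Acid 13 would be activated with carbonyldiimidazole and homologated with magnesium methyl malonate (Masamune–Brooks) to methyl (4R,6E,8R,10S)-8-(TBSO)-7-methyl-3-oxo-4-(propan-2-yl)-10-(TESO)dodec-6-en-11-ynoate F1. InBr3 (10–20 mol%) in CH2Cl2 at −20 °C would then give methyl (1R,3S,5S,7R,10S)-1-(TBSO)-8-oxo-3-(TESO)eudesm-4(15)-ene-9-carboxylate F2. Krapcho dealkoxycarbonylation (LiCl, wet DMSO, 130 °C) comes back to the route at ketone 18.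

2. Step 1. Enantiofacial discrimination at the enal may be poor, or the adduct may revert (retro-aldol) or dehydrate under the zinc alkoxide.

3. Step 12. Equatorial selectivity in the ketone reduction may be incomplete, or the allylic C3 silyloxy group may be lost reductively in the dissolving metal. The fallback sets out from ketone 18 and sets C8 by inversion. L-Selectride (THF, −78 °C) should attack from the unhindered equatorial side and give the axial alcohol (1R,3S,5S,7R,8R,10R)-1-(TBSO)-3-(TESO)eudesm-4(15)-en-8-ol F3 (8β-OH). Mitsunobu inversion (4-nitrobenzoic acid, PPh3, DIAD, toluene) would give (1R,3S,5S,7R,8S,10R)-1-(TBSO)-3-(TESO)eudesm-4(15)-en-8-yl 4-nitrobenzoate F4. Methanolysis (K2CO3, MeOH) comes back to the route at alcohol 19.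

Further compounds
F1 | step 11 | methyl (4R,6E,8R,10S)-8-(TBSO)-7-methyl-3-oxo-4-(propan-2-yl)-10-(TESO)dodec-6-en-11-ynoate | C#C[C@@H](O[Si](CC)(CC)CC)C[C@@H](O[Si](C)(C)C(C)(C)C)/C(C)=C/C[C@H](C(C)C)C(=O)CC(=O)OC
F2 | step 11 | methyl (1R,3S,5S,7R,10S)-1-(TBSO)-8-oxo-3-(TESO)eudesm-4(15)-ene-9-carboxylate (C9 epimers/enol) | C=C1[C@@H](O[Si](CC)(CC)CC)C[C@@H](O[Si](C)(C)C(C)(C)C)[C@]2(C)C(C(=O)OC)C(=O)[C@@H](C(C)C)C[C@@H]12
F3 | step 12 | (1R,3S,5S,7R,8R,10R)-1-(TBSO)-3-(TESO)eudesm-4(15)-en-8-ol (8β-OH) | C=C1[C@@H](O[Si](CC)(CC)CC)C[C@@H](O[Si](C)(C)C(C)(C)C)[C@]2(C)C[C@@H](O)[C@@H](C(C)C)C[C@@H]12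
F4 | step 12 | (1R,3S,5S,7R,8S,10R)-1-(TBSO)-3-(TESO)eudesm-4(15)-en-8-yl 4-nitrobenzoate | C=C1[C@@H](O[Si](CC)(CC)CC)C[C@@H](O[Si](C)(C)C(C)(C)C)[C@]2(C)C[C@H](OC(=O)c3ccc([N+](=O)[O-])cc3)[C@@H](C(C)C)C[C@@H]12
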